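Set the dusk run beside the spring run at 90.0 s: the starting material stands at 59.7 % in dusk and 59.7 % in spring, yet dusk holds more target, 21.9 % against 16.4 %.

| setting | spring | dusk | autumn | flask |
|---|---|---|---|---|
| starting material | 0.050 M | 0.050 M | 0.050 M | 0.050 M |
| first nucleophile | 1.3 equiv | 2 equiv | 0.90 equiv | 0.900 equiv |
| second nucleophile | 5 equiv | 5 equiv | 2.5 equiv | 5.00 equiv |
| remark | run made earlier | run made earlier | run made earlier |  |
| time |  |  |  | 2.5 min |

- spring (time / s: target / %, starting material / %): 12.0: 2.9, 93.9; 25.0: 6.0, 86.9; 40.0: 8.8, 79.2; 50.0: 11.0, 75.4; 60.0: 12.3, 70.7; 80.0: 15.8, 63.8; 90.0: 16.4, 59.7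
- dusk (time / s: target / %, starting material / %): 10.0: 2.9, 94.5; 12.0: 3.8, 93.7; 15.0: 4.4, 92.3; 25.0: 7.3, 86.7; 40.0: 11.1, 79.3; 60.0: 16.1, 71.1; 90.0: 21.9, 59.7
- autumn (time / s: target / %, starting material / %): 20.0: 3.4, 89.0; 40.0: 7.2, 79.5; 50.0: 9.5, 75.1; 80.0: 14.2, 63.9; 90.0: 15.0, 60.2

(scatter of a reading: 0.3 percentage points)



- amount of target in percent of the starting material charged, at 8.0 s, 40 s and 2.5 min

So you keep two accounts, one for time and one for shares. For time, dusk gives a first-order constant of 0.00573 s⁻¹ for the loss of starting material, and autumn, at 60.2 % after 90.0 s, sits beside it, as a rate-limiting step ahead of the target would.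

For shares, divide target by starting material lost. That selectivity reads 0.543 in dusk and 0.407 in spring. Now call N the first nucleophile present on average, charge less half the target made, and write the share as N/(N+c). Here c is the half-share loading, the first-nucleophile loading at which the intermediate gives target and everything else in equal parts. Dusk reads 1.59 and spring 1.78, so I carry their mean, 1.68. Autumn, with 2.5 equiv of second nucleophile, reads 1.36, lower than that mean, so I leave it out for this flask, which has 5.00 equiv.

Here is my ledger for the flask at 2.5 min. Starting material left is 42.3 %, and lost is 57.7 %. The share starts at 0.349 and averages 0.322, so target is 18.6 %. The remaining 39.1 % I book to products the readings don't show and nothing to the intermediate, so the books close at 100 % by construction. With the starting share, the reckoning gives 1.56 % at 8.0 s.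

The forecast says 1.6 %, 7 % and 18.9 %, from “Selectivity is about N/(N+c)”; its last point stands above mine.

The flask gives 1.54 %, 7.09 % and 19.1 %.

    starting material → intermediate (k = 0.00570 s⁻¹)
    first nucleophile + intermediate → target (k = 28.0 L mol⁻¹ s⁻¹)
    second nucleophile + intermediate → other capture product (k = 2.40 L mol⁻¹ s⁻¹)
    intermediate → solvolysis product (k = 1.60 s⁻¹)
    intermediate → side product (k = 0.0490 s⁻¹)

At 2.50 min the intermediate holds 0.0752 %, so the nothing booked for it moves the ledger by that much. Now take the half-share loading further along the same flask. At 25.0 min the starting material stands at 0.0194 %, so nearly all of it has been lost. Average N is then 0.726, which gives target at 30.2 %, and the flask holds 31.4 %.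

The readings were generated by integration from invented constants, and the scatter is random.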